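**Assumptions and numbering (one line each)**
- Stereochemistry as read from the SMILES: normal labdane decalin (5α-H, 9α-H, 10β-Me, 7β-OH, 18-OH = 4α-CH2OH) and a (4aS,5R,8aR) cis-fused core in which the C5 side chain, the 4a-chromone and H-8a are all on one face.
- Decalin atoms use labdane numbering (C11 = CH2 on C9, C17 = exocyclic CH2, C18 = 4α-CH2O); the bicyclic core uses naphthalene-1,4-dione numbering (C1=O next to C8a-H, C2-OMe, C4=O next to quaternary C4a, C5 bears C11).
- The (R)-O-methylmandelate auxiliary is assumed to favour the facial isomer drawn for 22; both facial isomers are separable diastereomers, and the (S)-acid is used instead if the sense is opposite.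

**Retrosynthetic overview**
1. In the target C11 is cis to the 4a-chromone, the anti-Alder (exo-type) relationship, so the first-choice biomimetic labdatriene + flavone-quinone Diels–Alder (endo, no facial control) is not used.
2. Key disconnection is C11–C12 (core C5–CH2): allylboration of a drimane C11 aldehyde by a ring-C allylboronate, then removal of the C11 hydroxyl.
3. The allylboronate comes from a stereochemical relay: endo Diels–Alder of the chromonyl methoxyquinone with a small chiral 1-acyloxydiene (O trans to chromone), Pd borylation with inversion (B cis), syn-SE2′ allylboration (C11 cis).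
4. Ring order: decalin A/B in one step by Ti(III) radical bicyclisation of a Sharpless epoxide of farnesyl acetate; flavone by Baker–Venkataraman; quinone ring D by CAN; ring C by the Diels–Alder.
5. The C1 ketone is parked as a TES ether from the Diels–Alder until after the coupling, to block C8a epimerisation and enedione side reactions.

---

**Step 1**
Reactants: 1, (2E,6E)-farnesyl acetate
Product: 2, (2E,6E,10E)-12-hydroxyfarnesyl acetate
Conditions: SeO2 (0.1 eq), t-BuOOH, salicylic acid (cat.), CH2Cl2, rt; then NaBH4, MeOH, 0 °C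
Reagents that add atoms: tert-butyl hydroperoxide, CC(C)(C)OO (oxygen source; SeO2, O=[Se]=O, catalyst)
Why: Sharpless SeO2/TBHP allylic oxidation (ene/[2,3]) selects the (E)-methyl of the electron-rich terminal alkene, and the borohydride quench returns any over-oxidised enal to 2.

**Step 2**
Reactants: 2, (2E,6E,10E)-12-hydroxyfarnesyl acetate
Product: 3, (2E,6E,10S,11S)-10,11-epoxy-12-hydroxyfarnesyl acetate
Conditions: Ti(OiPr)4 (cat.), L-(+)-diethyl tartrate, t-BuOOH, 4 Å MS, CH2Cl2, −20 °C
Reagents that add atoms: tert-butyl hydroperoxide, CC(C)(C)OO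
Why: Sharpless asymmetric epoxidation; L-(+)-DET gives the (S,S)-epoxy alcohol, the same sense as (3S)-oxidosqualene, and this one centre later dictates every decalin stereocentre.

**Step 3**
Reactants: 3, epoxy alcohol
Product: 4, 12-O-TBS ether of 3
Conditions: TBSCl, imidazole, DMF, 0 °C to rt
Reagents that add atoms: TBSCl, CC(C)(C)[Si](C)(C)Cl
Why: Silylation of the primary alcohol prevents Ti-alkoxide deoxygenation in step 4 and becomes the 18-O protecting group.

**Step 4**
Reactants: 4, TBS epoxide
Product: 5, 3β-hydroxy-18-(TBSO)drim-8(17)-en-11-yl acetate (trans-decalin; 4α-CH2OTBS, 4β-Me, 5α-H, 9α-H, 10β-Me)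
Conditions: Cp2TiCl2 (2.2 eq), Mn dust, THF, rt, slow addition; aqueous workup
Reagents that add atoms: none
Why: Nugent–RajanBabu Ti(III) epoxide opening gives the tertiary C4 radical, which undergoes 6-endo/6-endo chair–chair bicyclisation and Ti-mediated β-H loss to the exocyclic alkene; the equatorial C3–OTi fixes the trans-anti C5/C9/C10 centres and the larger CH2OTBS is expected to sit equatorial (α) at C4.

**Step 5**
Reactants: 5, 3β-alcohol
Product: 6, 3β-O-(phenoxythiocarbonyl) derivative of 5
Conditions: PhOC(S)Cl, DMAP, pyridine, CH2Cl2, rt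
Reagents that add atoms: phenyl chlorothionoformate, S=C(Cl)Oc1ccccc1
Why: Thionocarbonate formation (Robins variant of Barton–McCombie activation) under neutral conditions that leave the acetate and silyl ether untouched.

**Step 6**
Reactants: 6, thionocarbonate
Product: 7, 18-(TBSO)drim-8(17)-en-11-yl acetate
Conditions: Bu3SnH, AIBN, toluene, 100 °C
Reagents that add atoms: none (H from Bu3SnH)
Why: Barton–McCombie deoxygenation; the secondary C3 radical is simply reduced, no stereocentre is involved and the remote 1,1-disubstituted alkene is inert.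

**Step 7**
Reactants: 7, 3-deoxy acetate
Product: 8, 7α-hydroxy-18-(TBSO)drim-8(17)-en-11-yl acetate
Conditions: SeO2 (0.5 eq), t-BuOOH, CH2Cl2, 0 °C to rt
Reagents that add atoms: tert-butyl hydroperoxide, CC(C)(C)OO (SeO2 mediator)
Why: SeO2 allylic hydroxylation of the exocyclic methylene occurs at the ring CH2 (C7) from the α-face to give the axial 7α-alcohol, which is corrected in steps 8–9.

**Step 8**
Reactants: 8, 7α-alcohol
Product: 9, 7-oxo-18-(TBSO)drim-8(17)-en-11-yl acetate
Conditions: Dess–Martin periodinane, NaHCO3, CH2Cl2, 0 °C; used at once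
Reagents that add atoms: none
Why: Mild Dess–Martin oxidation gives the exo-methylene enone without isomerising the alkene into the ring.

**Step 9**
Reactants: 9, enone
Product: 10, 7β-hydroxy-18-(TBSO)drim-8(17)-en-11-yl acetate
Conditions: NaBH4, CeCl3·7H2O, MeOH, −78 °C
Reagents that add atoms: none (H from NaBH4)
Why: Luche 1,2-reduction with axial (α-face) hydride delivery gives the equatorial 7β-alcohol required by the target.

**Step 10**
Reactants: 10, 7β-alcohol
Product: 11, 7β,18-bis(TBSO)drim-8(17)-en-11-yl acetate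
Conditions: TBSOTf, 2,6-lutidine, CH2Cl2, −78 °C
Reagents that add atoms: TBSOTf, CC(C)(C)[Si](C)(C)OS(=O)(=O)C(F)(F)F
Why: Silylation of the hindered allylic alcohol without ionising it.

**Step 11**
Reactants: 11, acetate
Product: 12, 7β,18-bis(TBSO)drim-8(17)-en-11-ol
Conditions: K2CO3, MeOH, rt
Reagents that add atoms: none
Why: Methanolysis of the primary acetate; silyl ethers are stable.

**Step 12**
Reactants: 12, primary alcohol
Product: 13, 7β,18-bis(TBSO)drim-8(17)-en-11-al
Conditions: Dess–Martin periodinane, NaHCO3, CH2Cl2, 0 °C; used crude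
Reagents that add atoms: none
Why: Buffered Dess–Martin oxidation gives the β,γ-unsaturated aldehyde without C9 epimerisation or migration of the alkene into conjugation.

**Step 13**
Reactants: 14, 2′,4′,6′-trihydroxyacetophenone; 15, 2,4,5-trimethoxybenzoic acid
Product: 16, 5,7-dihydroxy-2′,4′,5′-trimethoxyflavone
Conditions: 15 to acid chloride ((COCl)2, cat. DMF); 14, LiHMDS (4.2 eq), THF, −78 °C, then the acid chloride; then AcOH, cat. H2SO4, 95 °C
Reagents that add atoms: none beyond 14 and 15
Why: One-pot Baker–Venkataraman-type C-aroylation of the lithium polyanion followed by acid cyclodehydration gives the flavone.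

**Step 14**
Reactants: 16, dihydroxyflavone
Product: 17, 5,7-bis(methoxymethoxy)-2′,4′,5′-trimethoxyflavone
Conditions: NaH, MOMCl, DMF, 0 °C to rt
Reagents that add atoms: chloromethyl methyl ether, COCCl
Why: Both phenols are capped as MOM ethers that survive oxidation, Lewis acid at low temperature, Pd and radicals and are removed by acid at the end.

**Step 15**
Reactants: 17, trimethoxyflavone
Product: 18, 2-[5,7-bis(methoxymethoxy)-4-oxochromen-2-yl]-5-methoxy-1,4-benzoquinone
Conditions: CAN (3 eq), MeCN/H2O, 0 °C, 15 min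
Reagents that add atoms: water, O
Why: CAN oxidative demethylation of the para-related 2′,5′-dimethoxy pair gives the p-quinone and leaves the 4′-OMe as the vinylogous-ester methoxy of the target.

**Step 16**
Reactants: 19, (E)-2-methylbut-2-enal (tiglic aldehyde); 20, (R)-O-methylmandelic acid
Product: 21, (1E)-2-methylbuta-1,3-dien-1-yl (R)-O-methylmandelate
Conditions: 20 to acid chloride ((COCl)2, cat. DMF); 19, t-BuOK, THF, −78 °C, then the acid chloride; E isomer isolated
Reagents that add atoms: none beyond 19 and 20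
Why: γ-Deprotonation of the enal and O-acylation of the dienolate gives a Trost-type chiral 1-acyloxydiene whose ester is later the allylic leaving group.

**Step 17**
Reactants: 18, chromonyl methoxyquinone; 21, chiral dienyl ester
Product: 22, (4aR,5S,8aR)-4a-[5,7-bis(MOMO)-4-oxochromen-2-yl]-2-methoxy-6-methyl-1,4-dioxo-1,4,4a,5,8,8a-hexahydronaphthalen-5-yl (R)-O-methylmandelate (cis-fused; 5-O trans to chromone)
Conditions: BF3·OEt2 (2 eq), CH2Cl2, −78 to −40 °C; minor facial diastereomer removed by chromatography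
Reagents that add atoms: none
Why: Lewis-acid Diels–Alder at the non-methoxylated quinone C=C, with the CH2 diene terminus bonding to the quinone CH (β to the BF3-bound vinylogous-ester carbonyl and conjugated to the chromone); suprafacial addition gives the cis fusion, the Alder endo mode puts the 5-acyloxy group cis to C4=O and trans to the chromone, and the mandelate controls the face.

**Step 18**
Reactants: 22, Diels–Alder adduct
Product: 23, C1 alcohol of 22 (C1 configuration irrelevant)
Conditions: NaBH4, CeCl3·7H2O, MeOH/CH2Cl2, −78 °C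
Reagents that add atoms: none (H from NaBH4)
Why: Luche reduction takes the electrophilic C1 ketone and not the hindered vinylogous-ester C4=O or the chromone, which removes the enolisable ketone (cis-to-trans epimerisation at C8a) and the Michael/radical-acceptor enedione for the next steps.

**Step 19**
Reactants: 23, C1 alcohol
Product: 24, C1 O-triethylsilyl ether of 23
Conditions: TESCl, imidazole, DMF, 0 °C
Reagents that add atoms: TESCl, CC[Si](CC)(CC)Cl
Why: The TES ether is not a π-allyl leaving group and can later be removed in the presence of TBS and MOM.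

**Step 20**
Reactants: 24, allylic mandelate
Product: 25, allylboronate: 7-(pinacolboryl)-Δ5 isomer, Bpin cis to the 4a-chromone and H-8a
Conditions: Pd2(dba)3 (5 mol %), B2pin2 (1.5 eq), DMSO, 50 °C; used crude
Reagents that add atoms: bis(pinacolato)diboron, CC1(C)OB(OC1(C)C)B1OC(C)(C)C(C)(C)O1
Why: Miyaura borylation of an allylic ester through a π-allyl-Pd: ionisation occurs with inversion and boron is delivered from Pd to the less hindered C7 terminus, so the oxygen at C5 (trans to chromone) is exchanged for boron at C7 on the opposite face (cis to chromone).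

**Step 21**
Reactants: 25, allylboronate; 13, drimane aldehyde
Product: 26, coupled C11 carbinol (either C11 epimer): C5 of the core now carries CH(OH)–C9 cis to the chromone, alkene back at C6=C7
Conditions: toluene, 4 Å MS, 60 °C, 48 h; aqueous NaHCO3 workup
Reagents that add atoms: none
Why: Carbonyl allylboration through a closed six-membered transition state is a syn-SE2′ process, so the new C11–C12 bond forms at C5 on the face that carried boron and sets the (5R) centre with C11 cis to the chromone and H-8a.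

**Step 22**
Reactants: 26, C11 carbinol
Product: 27, C11 O-(phenoxythiocarbonyl) derivative of 26
Conditions: PhOC(S)Cl, DMAP, MeCN, 40 °C
Reagents that add atoms: phenyl chlorothionoformate, S=C(Cl)Oc1ccccc1
Why: Thionocarbonate activation of the only free hydroxyl for Barton–McCombie deoxygenation.

**Step 23**
Reactants: 27, thionocarbonate
Product: 28, C11-methylene compound (full carbon skeleton; C1–OTES, 7,18-bis-OTBS, 5,7-bis-OMOM)
Conditions: Bu3SnH (0.3 M), AIBN, toluene, 90 °C
Reagents that add atoms: none (H from Bu3SnH)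
Why: Barton–McCombie deoxygenation; with C1 reduced the ring-D alkene is a polarity-mismatched vinylogous ester, so the C11 radical is trapped by tin hydride faster than it cyclises, and no stereocentre is touched.

**Step 24**
Reactants: 28, TES ether
Product: 29, C1 alcohol
Conditions: HF·pyridine, pyridine, THF, 0 °C
Reagents that add atoms: none
Why: Buffered fluoride removes the secondary TES ether faster than the TBS ethers and does not affect MOM groups or the enol ether.

**Step 25**
Reactants: 29, C1 alcohol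
Product: 30, 7,18-bis-O-TBS-5″,7″-bis-O-MOM dichrostachine A (C1 ketone restored)
Conditions: Dess–Martin periodinane, NaHCO3, CH2Cl2, 0 °C
Reagents that add atoms: none
Why: The only free hydroxyl is oxidised back to the 2-methoxy-ene-1,4-dione under non-basic conditions, so the cis ring fusion at C8a is kept.

**Step 26**
Reactants: 30, protected target
Product: 31, dichrostachine A
Conditions: HCl (about 1 M, from AcCl in MeOH), MeOH/THF, 0 °C to rt
Reagents that add atoms: none
Why: Anhydrous methanolic acid cleaves both aryl MOM ethers and both TBS ethers in one operation, and exchange at the methyl vinylogous ester is degenerate in methanol.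

---

**Compound list**
1 | (2E,6E)-farnesyl acetate | CC(C)=CCC/C(C)=C/CC/C(C)=C/COC(C)=O | starting material
2 | (2E,6E,10E)-12-hydroxyfarnesyl acetate | OC/C(C)=C/CC/C(C)=C/CC/C(C)=C/COC(C)=O | intermediate
3 | (10S,11S)-10,11-epoxy-12-hydroxyfarnesyl acetate | OC[C@]1(C)O[C@H]1CC/C(C)=C/CC/C(C)=C/COC(C)=O | intermediate
4 | 12-O-TBS ether of 3 | CC(C)(C)[Si](C)(C)OC[C@]1(C)O[C@H]1CC/C(C)=C/CC/C(C)=C/COC(C)=O | intermediate
5 | 3β-hydroxy-18-(TBSO)drim-8(17)-en-11-yl acetate | C=C1CC[C@H]2[C@](C)(CO[Si](C)(C)C(C)(C)C)[C@@H](O)CC[C@]2(C)[C@H]1COC(C)=O | intermediate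
6 | 3β-O-phenoxythiocarbonyl derivative of 5 | C=C1CC[C@H]2[C@](C)(CO[Si](C)(C)C(C)(C)C)[C@@H](OC(=S)Oc3ccccc3)CC[C@]2(C)[C@H]1COC(C)=O | intermediate
7 | 18-(TBSO)drim-8(17)-en-11-yl acetate | C=C1CC[C@H]2[C@](C)(CO[Si](C)(C)C(C)(C)C)CCC[C@]2(C)[C@H]1COC(C)=O | intermediate
8 | 7α-hydroxy-18-(TBSO)drim-8(17)-en-11-yl acetate | C=C1[C@H](O)C[C@H]2[C@](C)(CO[Si](C)(C)C(C)(C)C)CCC[C@]2(C)[C@H]1COC(C)=O | intermediate
9 | 7-oxo-18-(TBSO)drim-8(17)-en-11-yl acetate | C=C1C(=O)C[C@H]2[C@](C)(CO[Si](C)(C)C(C)(C)C)CCC[C@]2(C)[C@H]1COC(C)=O | intermediate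
10 | 7β-hydroxy-18-(TBSO)drim-8(17)-en-11-yl acetate | C=C1[C@@H](O)C[C@H]2[C@](C)(CO[Si](C)(C)C(C)(C)C)CCC[C@]2(C)[C@H]1COC(C)=O | intermediate
11 | 7β,18-bis(TBSO)drim-8(17)-en-11-yl acetate | C=C1[C@@H](O[Si](C)(C)C(C)(C)C)C[C@H]2[C@](C)(CO[Si](C)(C)C(C)(C)C)CCC[C@]2(C)[C@H]1COC(C)=O | intermediate
12 | 7β,18-bis(TBSO)drim-8(17)-en-11-ol | C=C1[C@@H](O[Si](C)(C)C(C)(C)C)C[C@H]2[C@](C)(CO[Si](C)(C)C(C)(C)C)CCC[C@]2(C)[C@H]1CO | intermediate
13 | 7β,18-bis(TBSO)drim-8(17)-en-11-al | C=C1[C@@H](O[Si](C)(C)C(C)(C)C)C[C@H]2[C@](C)(CO[Si](C)(C)C(C)(C)C)CCC[C@]2(C)[C@H]1C=O | intermediate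
14 | 2′,4′,6′-trihydroxyacetophenone | CC(=O)c1c(O)cc(O)cc1O | starting material
15 | 2,4,5-trimethoxybenzoic acid | COc1cc(OC)c(OC)cc1C(=O)O | starting material
16 | 5,7-dihydroxy-2′,4′,5′-trimethoxyflavone | COc1cc(OC)c(OC)cc1-c1cc(=O)c2c(O)cc(O)cc2o1 | intermediate
17 | 5,7-bis(methoxymethoxy)-2′,4′,5′-trimethoxyflavone | COc1cc(OC)c(OC)cc1-c1cc(=O)c2c(OCOC)cc(OCOC)cc2o1 | intermediate
18 | 2-[5,7-bis(MOMO)-4-oxochromen-2-yl]-5-methoxy-1,4-benzoquinone | COC1=CC(=O)C(=CC1=O)c1cc(=O)c2c(OCOC)cc(OCOC)cc2o1 | intermediate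
19 | (E)-2-methylbut-2-enal | C/C=C(\C)C=O | starting material
20 | (R)-O-methylmandelic acid | CO[C@@H](C(=O)O)c1ccccc1 | starting material
21 | (1E)-2-methylbuta-1,3-dien-1-yl (R)-O-methylmandelate | CO[C@H](c1ccccc1)C(=O)O/C=C(\C)C=C | intermediate
22 | Diels–Alder adduct, (4aR,5S,8aR), 5-mandelate trans to chromone | CO[C@H](c1ccccc1)C(=O)O[C@H]1C(C)=CC[C@H]2C(=O)C(OC)=CC(=O)[C@@]12c1cc(=O)c2c(OCOC)cc(OCOC)cc2o1 | intermediate
23 | C1 alcohol of 22 (C1 unassigned) | CO[C@H](c1ccccc1)C(=O)O[C@H]1C(C)=CC[C@H]2C(O)C(OC)=CC(=O)[C@@]12c1cc(=O)c2c(OCOC)cc(OCOC)cc2o1 | intermediate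
24 | C1 O-TES ether of 23 | CO[C@H](c1ccccc1)C(=O)O[C@H]1C(C)=CC[C@H]2C(O[Si](CC)(CC)CC)C(OC)=CC(=O)[C@@]12c1cc(=O)c2c(OCOC)cc(OCOC)cc2o1 | intermediate
25 | 7-Bpin-Δ5 allylboronate (B cis to chromone) | C1=C(C)[C@H](B3OC(C)(C)C(C)(C)O3)C[C@H]2C(O[Si](CC)(CC)CC)C(OC)=CC(=O)[C@@]12c1cc(=O)c2c(OCOC)cc(OCOC)cc2o1 | intermediate
26 | coupled C11 carbinol (C11 and C1 unassigned) | C=C1[C@@H](O[Si](C)(C)C(C)(C)C)C[C@H]2[C@](C)(CO[Si](C)(C)C(C)(C)C)CCC[C@]2(C)[C@H]1C(O)[C@@H]1C(C)=CC[C@H]2C(O[Si](CC)(CC)CC)C(OC)=CC(=O)[C@@]12c1cc(=O)c2c(OCOC)cc(OCOC)cc2o1 | intermediate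
27 | C11 O-phenoxythiocarbonyl derivative of 26 | C=C1[C@@H](O[Si](C)(C)C(C)(C)C)C[C@H]2[C@](C)(CO[Si](C)(C)C(C)(C)C)CCC[C@]2(C)[C@H]1C(OC(=S)Oc3ccccc3)[C@@H]1C(C)=CC[C@H]2C(O[Si](CC)(CC)CC)C(OC)=CC(=O)[C@@]12c1cc(=O)c2c(OCOC)cc(OCOC)cc2o1 | intermediate
28 | C11-deoxy compound, C1–OTES | C=C1[C@@H](O[Si](C)(C)C(C)(C)C)C[C@H]2[C@](C)(CO[Si](C)(C)C(C)(C)C)CCC[C@]2(C)[C@H]1C[C@@H]1C(C)=CC[C@H]2C(O[Si](CC)(CC)CC)C(OC)=CC(=O)[C@@]12c1cc(=O)c2c(OCOC)cc(OCOC)cc2o1 | intermediate
29 | C1 alcohol | C=C1[C@@H](O[Si](C)(C)C(C)(C)C)C[C@H]2[C@](C)(CO[Si](C)(C)C(C)(C)C)CCC[C@]2(C)[C@H]1C[C@@H]1C(C)=CC[C@H]2C(O)C(OC)=CC(=O)[C@@]12c1cc(=O)c2c(OCOC)cc(OCOC)cc2o1 | intermediate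
30 | bis-TBS, bis-MOM dichrostachine A | C=C1[C@@H](O[Si](C)(C)C(C)(C)C)C[C@H]2[C@](C)(CO[Si](C)(C)C(C)(C)C)CCC[C@]2(C)[C@H]1C[C@@H]1C(C)=CC[C@H]2C(=O)C(OC)=CC(=O)[C@@]12c1cc(=O)c2c(OCOC)cc(OCOC)cc2o1 | intermediate
31 | dichrostachine A | C=C1[C@@H](O)C[C@H]2[C@](C)(CO)CCC[C@]2(C)[C@H]1C[C@@H]1C(C)=CC[C@H]2C(=O)C(OC)=CC(=O)[C@@]12c1cc(=O)c2c(O)cc(O)cc2o1 | target

---

**Totals**
- Total steps: 26.
- Longest linear sequence: 18 (steps 1–12, then 21–26).

**Three steps most likely to fail, with approach-changing fallbacks**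
1. **Step 21, allylboration.** Two hindered partners react next to the quaternary C4a, on the chromone face. Fallback: reverse the polarity and make the bond without a C11 oxygen: suprafacial Pd(II) 1,3-acyloxy shift of 24 to the C7 ester, conversion to the C7 phosphate, then Cu-catalysed γ-selective anti-SN2′ allyl–alkyl coupling with the 9-BBN borate of the C11 iodide made from 12. The stereochemical outcome is the same and steps 22–23 are dropped.
2. **Step 17, Diels–Alder.** Risks are regiochemistry on the methoxyquinone, bond formation at the chromone-bearing carbon, and the facial bias of the auxiliary. Fallback: use 2-methoxycarbonyl-5-methoxybenzoquinone as a chelating dienophile with 1-acetoxy-2-methylbutadiene under a chiral Lewis acid (Evans-type lanthanide–pybox), carry the angular ester through the same borylation/allylboration relay, and build the chromone afterwards from the ester (aryl ynone formation and 6-endo cyclisation).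
3. **Step 4, Ti(III) bicyclisation.** Risks are moderate yield and incomplete C4 selectivity, because the C4 radical is planar. Fallback: switch to the cationic manifold with an allylsilane-terminated epoxy-polyene and MeAlCl2, where SN2-like anti opening of the (E)-epoxide fixes C4 (4α-CH2OR) and the silane fixes the exocyclic alkene.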